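**Assumption (remark on the chemistry):** the target is read as the (2S,3R)-trans isomer with an E double bond. In the diester intermediates the same spatial arrangement is (2S,3S), because the C3 ester outranks C2 in the CIP order. The racemate 11 is written as its two enantiomers joined by a dot. In step 13 two molecules of the acid 19 are consumed per molecule of the diol 16, one for each hydroxyl group.

## Structural features

The target is a trans-2-aryl-3-(acyloxymethyl)-2,3-dihydrobenzofuran: ring A (the benzo ring, with OMe at C7 and a side chain at C5) is fused to the dihydrofuran ring C, and ring B (4-hydroxy-3,5-dimethoxyphenyl) sits on C2. Two 4-hydroxybenzoyl groups esterify the C3 hydroxymethyl group and the terminal oxygen of an (E)-3-hydroxyprop-1-enyl chain at C5, so the molecule holds three free phenols, two carboxylic esters and one E-alkene. The only stereocentres, C2 (S) and C3 (R), are neighbours on ring C and trans to each other. The C2–O1 bond is a benzylic aryl ether para to the ring B phenol and can open to a quinone methide under acid or strong base, which would scramble C2. The side-chain ester is a cinnamyl-type ester with O1 para to the chain, so it ionises with acid or zerovalent palladium and does not survive hydrogenolysis; the esters are also base-labile and the phenols oxidisable. The real difficulty is the absolute configuration of the C2/C3 pair, together with an end-game whose last deprotection touches none of these groups. The key step exploits the array O1–C2(ring B)–C3–exocyclic carbon: an ortho-(arylethynyl)phenol of ring A already holds O1, C2, C3 and ring B, so forming O1–C2 and attaching one CO carbon at C3 completes ring C as an aromatic furan that is reduced later.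

## Logic of the disconnections

**21 ⇒ 20.** Three phenolic O–Si bonds are cut. The last operation on a molecule with a cinnamyl-type ester and a benzylic aryl ether para to a phenol should be neutral; fluoride meets this, whereas an acetal-type protecting group would need acid. The gain is that all three phenols carry one kind of group and are freed together. The forward step must cleave one hindered and two unhindered aryl silyl ethers without acyl transfer.

**20 ⇒ 16 + 19 (twice); 19 ⇒ 17.** Both acyl C–O bonds are cut. The two arms are the same acid, so one double esterification with two molecules of 19 installs them and the problem shrinks to a diol. The forward step must acylate an electron-rich allylic alcohol and a β-branched primary alcohol completely without ionising the former. The phenol of the acid is masked (17 to 19) so that it cannot compete.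

**16 ⇒ 15 ⇒ 14 ⇒ 13.** The allylic alcohol is taken back to an enoate, and the side-chain C=C bond is cut to an aldehyde and a two-carbon ylide. A stabilised ylide settles the E geometry. 14 is generated from 13 and consumed in the same flask, which demands an oxidant that takes the benzylic alcohol and leaves the C3 hydroxymethyl group.

**13 ⇒ 12.** Both carbinol carbons are raised to the ester level. The C3 ester is what the carbonylation delivers and what activates C2=C3 for reduction; the C5 ester is a robust placeholder for the side chain. The forward reduction must be faster than enolisation at C3.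

**12 ⇒ 11 ⇒ 10.** The C2–H and C3–H bonds are removed and both stereocentres vanish into a flat benzofuran. This separates the stereochemical problem from the skeletal one. The forward direction needs a trans-selective reduction of a tetrasubstituted β-aryloxy acrylate, for which a dissolving metal is dependable, and a resolution. An enantioselective hydrogenation of this tetrasubstituted 2-aryl-3-ester pattern is not something the plan should rest on.

**10 ⇒ 7 + 8 + 9.** O1–C2 and the exocyclic C3–carbonyl bond are cut. Ring C with its three substituents collapses to a diarylalkyne, one molecule of 8 and one of 9. The forward step must insert 8 into the C3–palladium bond before that bond is protonated.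

**7 ⇒ 6 ⇒ 5 + 3.** The C(sp2)–C(sp) bond between ring A and the alkyne is cut, giving two simple arenes. The phenol is acetylated during the coupling because a free ortho-iodophenol would cyclise without carbonylation; the acetate must then be removed without base-induced ring closure. In 7 the ring B oxygen carries a bulky silyl group so that the final deprotection can be done with fluoride.

**3 ⇒ 2 ⇒ 1; 5 ⇒ 4.** The alkyne carbon is removed (one-carbon homologation of an aldehyde) and the protecting groups are taken off, which leads to three commercial aromatics: 1, 4 and 17.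

## Other disconnections considered

**Alternative 1:** The cut goes through C2–C3 and O1–C2, so ring C is assembled from a one-carbon unit (C2 with ring B) and a four-atom unit (O1, C7a, C3a, C3 with its CH2O arm).
- Forward step: Cs2CO3 would eliminate toluenesulfinate from sulfone A2, unmasking its quinone methide form, and deprotonate sulfonium salt A3 to its ylide form. The ylide carbon adds to the exocyclic carbon (C2–C3) and the phenoxide then displaces the sulfide at the same carbon (O1–C2), giving A1.
- In favour: ring C and both stereocentres arise in one convergent operation, and anti displacement makes trans the natural outcome. The absolute configuration would come from a recoverable chiral sulfide and not from a resolution. C3 already has the alcohol oxidation level and both oxygens already carry fluoride-labile groups. The bromide permits a Heck-type introduction of the three-carbon chain in two steps, against three in the chosen plan. On stereochemical economy and on closeness of the key product to 21 this alternative is the better one.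
- Against: the quinone methide form of A2 carries an alkyl-type substituent on its exocyclic carbon and can tautomerise by a 1,5-hydrogen shift before it is intercepted. The ylide of the electron-rich benzyl group in A3 is only weakly stabilised, and its enantioselectivity depends on how reversible betaine formation is, which cannot be foreseen for this pair. A2 and A3 each need several steps, and a stoichiometric chiral sulfide is involved.
- Comparison: mechanistically this is a polar addition–substitution sequence without transition metal or CO, against a palladium-catalysed carbonylation that ends in an aromatic, stereochemically trivial product. The chosen plan is the more predictable in the ring-forming event and pays for it with a reduction and a resolution. In step count the two are about equal.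

**Alternative 2:** Only O1–C2 is cut; the carbon skeleton is the open-chain diaryl propanediol A5, in which the future C3 stereocentre is already present.
- Forward step: acid would remove both methoxymethyl ethers of A5 and ionise its benzylic alcohol to a cation stabilised by ring B (its quinone methide form once the phenol is free). The ring A phenol then closes ring C trans to the hydroxymethyl group, giving A4.
- In favour: the carbinol configuration of A5 need not be controlled, because ionisation erases it and the closure converges on the trans isomer. The remaining stereocentre sits on an obvious auxiliary-controlled aldol bond, so no resolution is needed; on this point the alternative is the better one. Acid is used before any cinnamyl ester exists, the reagents are cheap, and the closure is as simple as the chosen one.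
- Against: the cation can fragment with loss of the hydroxymethyl carbon (retro-Prins type) or eliminate instead of closing. A4 emerges with a free ring B phenol and a free primary alcohol, which must be protected again before the chain is introduced at the bromide. The ring A acetic acid unit needed for the aldol construction is not commercial.
- Comparison: only one ring bond is made in the key step, against two bonds and a three-component union in the chosen step. The trans preference is thermodynamic in both plans, which makes them equal there. The sequence would probably be one or two steps longer, mainly through auxiliary and protecting-group handling.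

**Alternative 3:** The cut is C3–C3a; the dihydrobenzofuran ester is traced to the six-membered (2S)-flavanone A7.
- Forward step: PhI(OAc)2 with trimethyl orthoformate and acid would iodinate the enol ether of A7 at C3. The ring A carbon then migrates from the ketal carbon to C3 as iodobenzene leaves, contracting the ring to the methyl ester A6.
- In favour: A6 is the tert-butyldimethylsilyl counterpart of 12, so both plans share the same end-game from there. The configuration at C2 would be carried over from A7 without a resolution and the trans ester would form directly, which is better than the chosen plan in step count and in stereochemical economy on paper.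
- Against: A7 must be made enantioenriched, and a flavanone with an electron-rich ring B racemises readily through its ring-opened enone form under acid or base; the contraction itself is run in strong acid. Migration of the electron-rich ring B from C2 to C3 (the isoflavone pathway) and simple dehydrogenation compete, and here ring A is made a poor migrating group by its para ester. The aryl silyl ether and the electron-rich arenes must also survive the iodine oxidant and the acid.
- Comparison: both plans arrive at the same kind of diester. The chosen key step has no competing skeletal pathway, only protonolysis against carbonylation, whereas this one depends on a migratory preference that the substituents of this target disfavour.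

Key step: step 6

## Route

Step 1
Reactants: 1 syringaldehyde (4-hydroxy-3,5-dimethoxybenzaldehyde)
Product: 2 3,5-dimethoxy-4-(triisopropylsilyloxy)benzaldehyde
Conditions: TIPSCl, imidazole, DMF, rt to 40 °C
Reagents that add atoms: triisopropylsilyl chloride, CC(C)[Si](Cl)(C(C)C)C(C)C
Why: Silylation of a phenol. The triisopropylsilyl ether, flanked by two methoxy groups, should survive carbonate, methoxide and hydride reagents and still leave with fluoride at the end, so that no acid is needed near the finished cinnamyl ester and benzylic ether.

Step 2
Reactants: 2 3,5-dimethoxy-4-(triisopropylsilyloxy)benzaldehyde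
Product: 3 (4-ethynyl-2,6-dimethoxyphenoxy)triisopropylsilane
Conditions: dimethyl (1-diazo-2-oxopropyl)phosphonate, K2CO3, MeOH, 0 °C to rt
Reagents that add atoms: dimethyl (1-diazo-2-oxopropyl)phosphonate, CC(=O)C(=[N+]=[N-])P(=O)(OC)OC
Why: Ohira–Bestmann homologation: the diazophosphonate anion freed by methanolysis adds to the non-enolisable aryl aldehyde, and the diazoalkene loses N2 with a 1,2-hydrogen shift to give the terminal alkyne.

Step 3
Reactants: 4 methyl 4-hydroxy-3-iodo-5-methoxybenzoate
Product: 5 methyl 4-acetoxy-3-iodo-5-methoxybenzoate
Conditions: Ac2O, pyridine, DMAP (cat.), CH2Cl2, rt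
Reagents that add atoms: acetic anhydride, CC(=O)OC(C)=O
Why: Acetylation of the phenol. A free ortho-iodophenol would close to the carbonyl-free benzofuran under the PdCl2(PPh3)2/CuI conditions of step 4 right after coupling, and the acetate prevents this.

Step 4
Reactants: 5 methyl 4-acetoxy-3-iodo-5-methoxybenzoate; 3 (4-ethynyl-2,6-dimethoxyphenoxy)triisopropylsilane
Product: 6 methyl 4-acetoxy-3-methoxy-5-{[3,5-dimethoxy-4-(triisopropylsilyloxy)phenyl]ethynyl}benzoate
Conditions: PdCl2(PPh3)2 (3 mol %), CuI (5 mol %), Et3N, THF, rt, degassed
Reagents that add atoms: none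
Why: Sonogashira coupling of an aryl iodide with a terminal alkyne forms the C(sp2)–C(sp) bond at room temperature; aryl acetate, methyl ester and silyl ether are inert to the tertiary amine.

Step 5
Reactants: 6 methyl 4-acetoxy-3-methoxy-5-{[3,5-dimethoxy-4-(triisopropylsilyloxy)phenyl]ethynyl}benzoate
Product: 7 methyl 4-hydroxy-3-methoxy-5-{[3,5-dimethoxy-4-(triisopropylsilyloxy)phenyl]ethynyl}benzoate
Conditions: N2H4·H2O, THF/MeOH, 0 °C
Reagents that add atoms: none
Why: Hydrazinolysis of an aryl acetate is much faster than attack on the methyl benzoate or the silyl ether. The weakly basic, metal-free medium at 0 °C should not trigger 5-endo closure to the 3-unsubstituted benzofuran, provided copper and palladium residues from step 4 have been removed.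

Step 6
Reactants: 7 methyl 4-hydroxy-3-methoxy-5-{[3,5-dimethoxy-4-(triisopropylsilyloxy)phenyl]ethynyl}benzoate; 8 carbon monoxide; 9 methanol
Product: 10 dimethyl 7-methoxy-2-[3,5-dimethoxy-4-(triisopropylsilyloxy)phenyl]benzofuran-3,5-dicarboxylate
Conditions: PdI2 (5 mol %), thiourea (10 mol %), CBr4, Cs2CO3, CO (1 atm), MeOH, 40 °C
Reagents that add atoms: carbon monoxide 8, [C-]#[O+]; methanol 9, CO (both are the numbered reactants above)
Why: Divalent palladium (PdI2 kept in solution by thiourea) coordinates the alkyne of 7, and the phenoxide attacks the alkyne carbon that carries ring B from the face opposite the metal; this 5-endo-dig closure forms O1–C2, closes ring C and leaves a C3–palladium bond. Insertion of 8 gives the acylpalladium species, which 9 cleaves to the methyl ester (the exocyclic C3–carbonyl bond) with release of zerovalent palladium, and CBr4 returns the metal to the divalent state. The closest known reaction type is the palladium-catalysed oxidative cyclisation–alkoxycarbonylation of ortho-alkynylphenols to 2-substituted benzofuran-3-carboxylates. No stereocentre is formed; the product is flat and both stereocentres are set later, in steps 7 and 8. Regiochemistry is not in doubt, because the ortho-tethered oxygen can reach only the distal, aryl-bearing alkyne carbon, the 4-exo mode being prohibitively strained. The selectivity that matters is capture of the C3–palladium bond by CO against its protonolysis to the 3-unsubstituted benzofuran: the carbonate keeps the medium free of acid, and CO saturation with the sulfur ligand favours migratory insertion. The hindered aryl silyl ether, the methyl ester and the aryl methyl ethers are expected to be spectators.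

Step 7
Reactants: 10 dimethyl 7-methoxy-2-[3,5-dimethoxy-4-(triisopropylsilyloxy)phenyl]benzofuran-3,5-dicarboxylate
Product: 11 racemic dimethyl (2S*,3S*)-7-methoxy-2-[3,5-dimethoxy-4-(triisopropylsilyloxy)phenyl]-2,3-dihydrobenzofuran-3,5-dicarboxylate (trans)
Conditions: Mg turnings, MeOH/THF, 0 °C to rt; aq. NH4Cl
Reagents that add atoms: none
Why: Magnesium in methanol is an established single-electron reductant for 2-arylbenzofuran-3-carboxylates, whose C2=C3 bond is a β-aryloxy acrylate. Protonation at C2 and then at C3 under equilibrating magnesium methoxide conditions places ring B and the ester trans, which sets the relative configuration of both stereocentres; the C5 benzoate and the silyl ether are not reduced.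

Step 8
Reactants: 11 racemic dimethyl (2S*,3S*)-7-methoxy-2-[3,5-dimethoxy-4-(triisopropylsilyloxy)phenyl]-2,3-dihydrobenzofuran-3,5-dicarboxylate
Product: 12 dimethyl (2S,3S)-7-methoxy-2-[3,5-dimethoxy-4-(triisopropylsilyloxy)phenyl]-2,3-dihydrobenzofuran-3,5-dicarboxylate
Conditions: preparative SFC, amylose tris(3,5-dimethylphenylcarbamate) stationary phase, CO2/MeOH
Reagents that add atoms: none
Why: Resolution by chromatography on a chiral stationary phase is a physical separation that changes no bond and fixes the absolute configuration; the (2S,3S) fraction would be identified by comparing its electronic circular dichroism with the calculated curve and finally by correlation with 21. The mirror-image fraction could in principle be dehydrogenated with DDQ back to 10 and recycled.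

Step 9
Reactants: 12 dimethyl (2S,3S)-7-methoxy-2-[3,5-dimethoxy-4-(triisopropylsilyloxy)phenyl]-2,3-dihydrobenzofuran-3,5-dicarboxylate
Product: 13 {(2S,3R)-7-methoxy-2-[3,5-dimethoxy-4-(triisopropylsilyloxy)phenyl]-2,3-dihydrobenzofuran-3,5-diyl}dimethanol
Conditions: LiAlH4, THF, 0 °C; then H2O, aq. NaOH
Reagents that add atoms: none
Why: Hydride reduction of both methyl esters to primary alcohols; at 0 °C it should outrun enolisation at C3, so the trans arrangement persists. The C3 descriptor becomes R only through the change in CIP ranking.

Step 10
Reactants: 13 {(2S,3R)-7-methoxy-2-[3,5-dimethoxy-4-(triisopropylsilyloxy)phenyl]-2,3-dihydrobenzofuran-3,5-diyl}dimethanol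
Product: 15 methyl (E)-3-{(2S,3R)-3-(hydroxymethyl)-7-methoxy-2-[3,5-dimethoxy-4-(triisopropylsilyloxy)phenyl]-2,3-dihydrobenzofuran-5-yl}prop-2-enoate, via C5 aldehyde 14 (not isolated)
Conditions: MnO2 (activated, excess), Ph3P=CHCO2Me, CH2Cl2, rt to 40 °C
Reagents that add atoms: methyl (triphenylphosphoranylidene)acetate, COC(=O)C=P(c1ccccc1)(c1ccccc1)c1ccccc1
Why: Tandem oxidation–Wittig reaction: MnO2 oxidises only the benzylic alcohol, the C3 hydroxymethyl group not being activated, and the aldehyde is trapped in the flask by the stabilised ylide, which gives the E-enoate.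

Step 11
Reactants: 15 methyl (E)-3-{(2S,3R)-3-(hydroxymethyl)-7-methoxy-2-[3,5-dimethoxy-4-(triisopropylsilyloxy)phenyl]-2,3-dihydrobenzofuran-5-yl}prop-2-enoate
Product: 16 (E)-3-{(2S,3R)-3-(hydroxymethyl)-7-methoxy-2-[3,5-dimethoxy-4-(triisopropylsilyloxy)phenyl]-2,3-dihydrobenzofuran-5-yl}prop-2-en-1-ol
Conditions: i-Bu2AlH, CH2Cl2, −78 °C; aq. potassium sodium tartrate (KNaC4H4O6)
Reagents that add atoms: none
Why: 1,2-Reduction of an α,β-unsaturated ester by i-Bu2AlH at low temperature gives the allylic alcohol without touching the double bond; the free hydroxyl group only consumes one equivalent of hydride.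

Step 12
Reactants: 17 4-hydroxybenzoic acid
Product: 19 4-(tert-butyldimethylsilyloxy)benzoic acid, via bis-silylated acid 18 (not isolated)
Conditions: TBSCl, imidazole, DMF, rt; then AcOH/THF/H2O, rt
Reagents that add atoms: tert-butyldimethylsilyl chloride, CC(C)(C)[Si](C)(C)Cl
Why: Exhaustive silylation followed by selective hydrolysis of the far more labile silyl ester under mild aqueous acid leaves the aryl silyl ether. This masks the phenol of the acid so that it cannot compete as a nucleophile in step 13.

Step 13
Reactants: 16 (E)-3-{(2S,3R)-3-(hydroxymethyl)-7-methoxy-2-[3,5-dimethoxy-4-(triisopropylsilyloxy)phenyl]-2,3-dihydrobenzofuran-5-yl}prop-2-en-1-ol; 19 4-(tert-butyldimethylsilyloxy)benzoic acid (two molecules per molecule of 16)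
Product: 20 {(2S,3R)-5-[(E)-3-{[4-(tert-butyldimethylsilyloxy)benzoyl]oxy}prop-1-enyl]-7-methoxy-2-[3,5-dimethoxy-4-(triisopropylsilyloxy)phenyl]-2,3-dihydrobenzofuran-3-yl}methyl 4-(tert-butyldimethylsilyloxy)benzoate
Conditions: 19 (2.4 equiv), EDC·HCl (3 equiv), DMAP, CH2Cl2, 0 °C to rt
Reagents that add atoms: 4-(tert-butyldimethylsilyloxy)benzoic acid 19, OC(=O)c1ccc(O[Si](C)(C)C(C)(C)C)cc1 (the second molecule of the numbered reactant above; it supplies the second acyl group)
Why: Steglich esterification acylates both primary alcohols through the acylpyridinium ion under near-neutral conditions, which avoids ionisation of the electron-rich cinnamyl alcohol; each hydroxyl group takes up one molecule of 19 with loss of water. The stereocentres are remote from the reacting oxygen atoms.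

Step 14
Reactants: 20 {(2S,3R)-5-[(E)-3-{[4-(tert-butyldimethylsilyloxy)benzoyl]oxy}prop-1-enyl]-7-methoxy-2-[3,5-dimethoxy-4-(triisopropylsilyloxy)phenyl]-2,3-dihydrobenzofuran-3-yl}methyl 4-(tert-butyldimethylsilyloxy)benzoate
Product: 21 quiquesetinerviusin B, {(2S,3R)-2-(4-hydroxy-3,5-dimethoxyphenyl)-5-[(E)-3-(4-hydroxybenzoyloxy)prop-1-enyl]-7-methoxy-2,3-dihydrobenzofuran-3-yl}methyl 4-hydroxybenzoate
Conditions: Bu4NF, AcOH (1:1), THF, 0 °C to rt
Reagents that add atoms: none
Why: Fluoride cleaves all three aryl silyl ethers, driven by the strong Si–F bond and the phenoxide leaving groups. Acetic acid buffers the phenoxides, so neither acyl transfer nor quinone methide opening of ring C is expected, and no acid strong enough to ionise the cinnamyl ester is present.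

## Compound list

1 | syringaldehyde (4-hydroxy-3,5-dimethoxybenzaldehyde) | COc1cc(C=O)cc(OC)c1O | starting material
2 | 3,5-dimethoxy-4-(triisopropylsilyloxy)benzaldehyde | COc1cc(C=O)cc(OC)c1O[Si](C(C)C)(C(C)C)C(C)C | intermediate
3 | (4-ethynyl-2,6-dimethoxyphenoxy)triisopropylsilane | COc1cc(C#C)cc(OC)c1O[Si](C(C)C)(C(C)C)C(C)C | intermediate
4 | methyl 4-hydroxy-3-iodo-5-methoxybenzoate | COC(=O)c1cc(I)c(O)c(OC)c1 | starting material
5 | methyl 4-acetoxy-3-iodo-5-methoxybenzoate | COC(=O)c1cc(I)c(OC(C)=O)c(OC)c1 | intermediate
6 | methyl 4-acetoxy-3-methoxy-5-{[3,5-dimethoxy-4-(triisopropylsilyloxy)phenyl]ethynyl}benzoate | COC(=O)c1cc(OC)c(OC(C)=O)c(C#Cc2cc(OC)c(O[Si](C(C)C)(C(C)C)C(C)C)c(OC)c2)c1 | intermediate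
7 | methyl 4-hydroxy-3-methoxy-5-{[3,5-dimethoxy-4-(triisopropylsilyloxy)phenyl]ethynyl}benzoate | COC(=O)c1cc(OC)c(O)c(C#Cc2cc(OC)c(O[Si](C(C)C)(C(C)C)C(C)C)c(OC)c2)c1 | intermediate
8 | carbon monoxide | [C-]#[O+] | starting material
9 | methanol | CO | starting material
10 | dimethyl 7-methoxy-2-[3,5-dimethoxy-4-(triisopropylsilyloxy)phenyl]benzofuran-3,5-dicarboxylate | COc1cc(-c2oc3c(OC)cc(C(=O)OC)cc3c2C(=O)OC)cc(OC)c1O[Si](C(C)C)(C(C)C)C(C)C | intermediate
11 | racemic trans dimethyl (2S*,3S*)-7-methoxy-2-[3,5-dimethoxy-4-(triisopropylsilyloxy)phenyl]-2,3-dihydrobenzofuran-3,5-dicarboxylate (both enantiomers shown) | COc1cc([C@H]2Oc3c(OC)cc(C(=O)OC)cc3[C@@H]2C(=O)OC)cc(OC)c1O[Si](C(C)C)(C(C)C)C(C)C.COc1cc([C@@H]2Oc3c(OC)cc(C(=O)OC)cc3[C@H]2C(=O)OC)cc(OC)c1O[Si](C(C)C)(C(C)C)C(C)C | intermediate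
12 | dimethyl (2S,3S)-7-methoxy-2-[3,5-dimethoxy-4-(triisopropylsilyloxy)phenyl]-2,3-dihydrobenzofuran-3,5-dicarboxylate | COc1cc([C@H]2Oc3c(OC)cc(C(=O)OC)cc3[C@@H]2C(=O)OC)cc(OC)c1O[Si](C(C)C)(C(C)C)C(C)C | intermediate
13 | {(2S,3R)-7-methoxy-2-[3,5-dimethoxy-4-(triisopropylsilyloxy)phenyl]-2,3-dihydrobenzofuran-3,5-diyl}dimethanol | COc1cc([C@H]2Oc3c(OC)cc(CO)cc3[C@@H]2CO)cc(OC)c1O[Si](C(C)C)(C(C)C)C(C)C | intermediate
14 | (2S,3R)-3-(hydroxymethyl)-7-methoxy-2-[3,5-dimethoxy-4-(triisopropylsilyloxy)phenyl]-2,3-dihydrobenzofuran-5-carbaldehyde | COc1cc([C@H]2Oc3c(OC)cc(C=O)cc3[C@@H]2CO)cc(OC)c1O[Si](C(C)C)(C(C)C)C(C)C | intermediate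
15 | methyl (E)-3-{(2S,3R)-3-(hydroxymethyl)-7-methoxy-2-[3,5-dimethoxy-4-(triisopropylsilyloxy)phenyl]-2,3-dihydrobenzofuran-5-yl}prop-2-enoate | COc1cc([C@H]2Oc3c(OC)cc(/C=C/C(=O)OC)cc3[C@@H]2CO)cc(OC)c1O[Si](C(C)C)(C(C)C)C(C)C | intermediate
16 | (E)-3-{(2S,3R)-3-(hydroxymethyl)-7-methoxy-2-[3,5-dimethoxy-4-(triisopropylsilyloxy)phenyl]-2,3-dihydrobenzofuran-5-yl}prop-2-en-1-ol | COc1cc([C@H]2Oc3c(OC)cc(/C=C/CO)cc3[C@@H]2CO)cc(OC)c1O[Si](C(C)C)(C(C)C)C(C)C | intermediate
17 | 4-hydroxybenzoic acid | OC(=O)c1ccc(O)cc1 | starting material
18 | tert-butyldimethylsilyl 4-(tert-butyldimethylsilyloxy)benzoate | CC(C)(C)[Si](C)(C)OC(=O)c1ccc(O[Si](C)(C)C(C)(C)C)cc1 | intermediate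
19 | 4-(tert-butyldimethylsilyloxy)benzoic acid | OC(=O)c1ccc(O[Si](C)(C)C(C)(C)C)cc1 | intermediate
20 | {(2S,3R)-5-[(E)-3-{[4-(tert-butyldimethylsilyloxy)benzoyl]oxy}prop-1-enyl]-7-methoxy-2-[3,5-dimethoxy-4-(triisopropylsilyloxy)phenyl]-2,3-dihydrobenzofuran-3-yl}methyl 4-(tert-butyldimethylsilyloxy)benzoate | COc1cc([C@H]2Oc3c(OC)cc(/C=C/COC(=O)c4ccc(O[Si](C)(C)C(C)(C)C)cc4)cc3[C@@H]2COC(=O)c2ccc(O[Si](C)(C)C(C)(C)C)cc2)cc(OC)c1O[Si](C(C)C)(C(C)C)C(C)C | intermediate
21 | quiquesetinerviusin B, {(2S,3R)-2-(4-hydroxy-3,5-dimethoxyphenyl)-5-[(E)-3-(4-hydroxybenzoyloxy)prop-1-enyl]-7-methoxy-2,3-dihydrobenzofuran-3-yl}methyl 4-hydroxybenzoate | COc1cc([C@H]2Oc3c(OC)cc(/C=C/COC(=O)c4ccc(O)cc4)cc3[C@@H]2COC(=O)c2ccc(O)cc2)cc(OC)c1O | target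

## Step count and least certain steps

Total step count: 14 (13 on the main line and 1 for the acid 19). Longest linear sequence: 12 steps (from 1: steps 1, 2, 4, 5, 6, 7, 8, 9, 10, 11, 13, 14).

**Step 6 (key step).** The C3–palladium bond may be protonated before CO inserts, giving cyclisation without carbonylation; this is most likely if CO transfer into solution is slow or acid builds up. Carbonate in warm methanol may also strip the aryl silyl ether. Fallback: setting out from 7, iodocyclisation (I2, NaHCO3, MeCN, rt) should give methyl 3-iodo-7-methoxy-2-[3,5-dimethoxy-4-(triisopropylsilyloxy)phenyl]benzofuran-5-carboxylate F1. Methoxycarbonylation of this aryl iodide (PdCl2(PPh3)2, CO, MeOH, Et3N, DMF, 70 °C) comes back to the route at 10. The same two bonds are then made in two operations, O1–C2 by iodonium activation and the C3–carbonyl bond by a zerovalent/divalent palladium cycle that has no protonolysis branch.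

**Step 7.** Over-reduction is the main danger: the magnesium ester enolate can expel the ring A phenoxide by β-elimination, and the opened acrylate would then be reduced further. Incomplete equilibration to trans and slow methanolysis of the silyl ether are lesser risks. Fallback: setting out from 10, catalytic hydrogenation (H2, Rh/Al2O3, EtOAc, pressure) adds hydrogen to one face and should give the racemic cis diester dimethyl (2S*,3R*)-7-methoxy-2-[3,5-dimethoxy-4-(triisopropylsilyloxy)phenyl]-2,3-dihydrobenzofuran-3,5-dicarboxylate F2. Epimerisation at C3 with DBU in toluene then comes back to the route at 11.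

**Step 8.** The separation may be too small or the throughput too low for preparative work, and the assignment of the absolute configuration rests on a chiroptical comparison. Fallback (covalent resolution): setting out from 11, LiAlH4 reduction gives the racemic diol {(2S*,3R*)-7-methoxy-2-[3,5-dimethoxy-4-(triisopropylsilyloxy)phenyl]-2,3-dihydrobenzofuran-3,5-diyl}dimethanol F3. Esterification with (S)-2-methoxy-2-phenylacetic acid (EDC·HCl, DMAP) gives two diastereomers, separable on silica or by crystallisation: the bis[(S)-2-methoxy-2-phenylacetate] of the (2S,3R)-diol F4 and the bis[(S)-2-methoxy-2-phenylacetate] of the (2R,3S)-diol F5. Reductive cleavage of F4 with LiAlH4 comes back to the route at 13.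

**Step 14.** Removal of the hindered triisopropylsilyl group may lag behind the two unhindered ones under buffered conditions; forcing it with unbuffered fluoride would invite phenoxide-induced acyl transfer and opening of ring C. Fallback (last step without protecting groups on the arms): setting out from 16, Bu4NF in THF removes the silyl group, where no ester is yet present, to give (E)-3-[(2S,3R)-2-(4-hydroxy-3,5-dimethoxyphenyl)-3-(hydroxymethyl)-7-methoxy-2,3-dihydrobenzofuran-5-yl]prop-2-en-1-ol F6. A Mitsunobu esterification with unprotected 17 (PPh3, DIAD, THF, 0 °C) then comes back to the route at 21; the carboxylic acid is far more acidic than any phenol present and should be the only competent nucleophile.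

**Step 2.** Methanolysis of the aryl silyl ether may occur while the para-formyl group still makes the phenoxide a good leaving group; the freed phenoxide would then shut down the homologation. Fallback (Corey–Fuchs sequence, no protic base): setting out from 2, CBr4/PPh3 in CH2Cl2 gives [4-(2,2-dibromoethenyl)-2,6-dimethoxyphenoxy]triisopropylsilane F7. Treatment with n-BuLi (2 equiv, THF, −78 °C) and then water comes back to the route at 3.

## Further compounds

F1 | step 6 | methyl 3-iodo-7-methoxy-2-[3,5-dimethoxy-4-(triisopropylsilyloxy)phenyl]benzofuran-5-carboxylate | COc1cc(-c2oc3c(OC)cc(C(=O)OC)cc3c2I)cc(OC)c1O[Si](C(C)C)(C(C)C)C(C)C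
F2 | step 7 | racemic cis dimethyl (2S*,3R*)-7-methoxy-2-[3,5-dimethoxy-4-(triisopropylsilyloxy)phenyl]-2,3-dihydrobenzofuran-3,5-dicarboxylate (both enantiomers shown) | COc1cc([C@H]2Oc3c(OC)cc(C(=O)OC)cc3[C@H]2C(=O)OC)cc(OC)c1O[Si](C(C)C)(C(C)C)C(C)C.COc1cc([C@@H]2Oc3c(OC)cc(C(=O)OC)cc3[C@@H]2C(=O)OC)cc(OC)c1O[Si](C(C)C)(C(C)C)C(C)C
F3 | step 8 | racemic trans {(2S*,3R*)-7-methoxy-2-[3,5-dimethoxy-4-(triisopropylsilyloxy)phenyl]-2,3-dihydrobenzofuran-3,5-diyl}dimethanol (both enantiomers shown) | COc1cc([C@H]2Oc3c(OC)cc(CO)cc3[C@@H]2CO)cc(OC)c1O[Si](C(C)C)(C(C)C)C(C)C.COc1cc([C@@H]2Oc3c(OC)cc(CO)cc3[C@H]2CO)cc(OC)c1O[Si](C(C)C)(C(C)C)C(C)C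
F4 | step 8 | bis[(S)-2-methoxy-2-phenylacetate] of the (2S,3R)-diol | COc1cc([C@H]2Oc3c(OC)cc(COC(=O)[C@@H](OC)c4ccccc4)cc3[C@@H]2COC(=O)[C@@H](OC)c2ccccc2)cc(OC)c1O[Si](C(C)C)(C(C)C)C(C)C
F5 | step 8 | bis[(S)-2-methoxy-2-phenylacetate] of the (2R,3S)-diol | COc1cc([C@@H]2Oc3c(OC)cc(COC(=O)[C@@H](OC)c4ccccc4)cc3[C@H]2COC(=O)[C@@H](OC)c2ccccc2)cc(OC)c1O[Si](C(C)C)(C(C)C)C(C)C
F6 | step 14 | (E)-3-[(2S,3R)-2-(4-hydroxy-3,5-dimethoxyphenyl)-3-(hydroxymethyl)-7-methoxy-2,3-dihydrobenzofuran-5-yl]prop-2-en-1-ol | COc1cc([C@H]2Oc3c(OC)cc(/C=C/CO)cc3[C@@H]2CO)cc(OC)c1O
F7 | step 2 | [4-(2,2-dibromoethenyl)-2,6-dimethoxyphenoxy]triisopropylsilane | COc1cc(C=C(Br)Br)cc(OC)c1O[Si](C(C)C)(C(C)C)C(C)C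
A1 | alternative 1 | (2S,3R)-5-bromo-3-[(tert-butyldimethylsilyloxy)methyl]-2-[4-(tert-butyldimethylsilyloxy)-3,5-dimethoxyphenyl]-7-methoxy-2,3-dihydrobenzofuran | COc1cc([C@H]2Oc3c(OC)cc(Br)cc3[C@@H]2CO[Si](C)(C)C(C)(C)C)cc(OC)c1O[Si](C)(C)C(C)(C)C
A2 | alternative 1 | 4-bromo-2-[2-(tert-butyldimethylsilyloxy)-1-(4-methylbenzenesulfonyl)ethyl]-6-methoxyphenol (racemic at the sulfonyl-bearing carbon) | COc1cc(Br)cc(C(CO[Si](C)(C)C(C)(C)C)S(=O)(=O)c2ccc(C)cc2)c1O
A3 | alternative 1 | trans-1-[4-(tert-butyldimethylsilyloxy)-3,5-dimethoxybenzyl]-2,5-dimethylthiolan-1-ium trifluoromethanesulfonate (one enantiomer of the sulfide, whose hand the structure does not show; the sense of induction would have to be matched to the target series) | CC1CCC(C)[S+]1Cc1cc(OC)c(O[Si](C)(C)C(C)(C)C)c(OC)c1.[O-]S(=O)(=O)C(F)(F)F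
A4 | alternative 2 | [(2S,3R)-5-bromo-2-(4-hydroxy-3,5-dimethoxyphenyl)-7-methoxy-2,3-dihydrobenzofuran-3-yl]methanol | COc1cc([C@H]2Oc3c(OC)cc(Br)cc3[C@@H]2CO)cc(OC)c1O
A5 | alternative 2 | (2R)-2-[5-bromo-3-methoxy-2-(methoxymethoxy)phenyl]-1-[3,5-dimethoxy-4-(methoxymethoxy)phenyl]propane-1,3-diol (either epimer at C1) | COCOc1c(OC)cc(Br)cc1[C@H](CO)C(O)c1cc(OC)c(OCOC)c(OC)c1
A6 | alternative 3 | dimethyl (2S,3S)-2-[4-(tert-butyldimethylsilyloxy)-3,5-dimethoxyphenyl]-7-methoxy-2,3-dihydrobenzofuran-3,5-dicarboxylate | COc1cc([C@H]2Oc3c(OC)cc(C(=O)OC)cc3[C@@H]2C(=O)OC)cc(OC)c1O[Si](C)(C)C(C)(C)C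
A7 | alternative 3 | methyl (2S)-2-[4-(tert-butyldimethylsilyloxy)-3,5-dimethoxyphenyl]-8-methoxy-4-oxochromane-6-carboxylate | COC(=O)c1cc(OC)c2O[C@H](c3cc(OC)c(O[Si](C)(C)C(C)(C)C)c(OC)c3)CC(=O)c2c1
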